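The readings stem from a simulated flask for substances that don't exist, and the scatter is random.

**Equal rates.** At 10.0 min the ratio of molar target in the epsilon run to that in the eta run is 1.01, although epsilon holds twice the electrophile. This reckoning therefore takes target as made at a steady rate (zero order in electrophile) while electrophile lasts.

the same everywhere: gas 8.5 mM (held)

| charge | electrophile | free base | remark | time |
|---|---|---|---|---|
| eta | 0.12 M | 0.12 M | run made earlier |  |
| epsilon | 0.24 M | 0.12 M | run made earlier |  |
| north-east | 0.12 M | 0.120 M (fed, over 80 min) | all else is in the flask from the start; the feed brings no volume worth counting | 1.5 h |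
| south-east | 0.12 M | 0.120 M | everything together at the start | 1.5 h |
| north-west | 0.12 M (in portions, 5, over 80 min) | 0.120 M | first portion at the start, last at 80 min | 1.5 h |
| south-west | 0.12 M (fed, over 80 min) | 0.120 M | all else is in the flask from the start; the feed brings no volume worth counting | 1.5 h |

| run | time / min | target / % |
|---|---|---|
| eta | 4.00 | 7.6 |
| eta | 10.0 | 16.5 |
| eta | 20.0 | 28.7 |
| eta | 30.0 | 36.2 |
| eta | 40.0 | 42.2 |
| eta | 50.0 | 45.3 |
| epsilon | 1.50 | 1.5 |
| epsilon | 3.00 | 2.9 |
| epsilon | 5.00 | 4.9 |
| epsilon | 6.00 | 5.4 |
| epsilon | 8.00 | 7.4 |
| epsilon | 10.0 | 8.3 |

(readings scatter by 0.3 percentage points)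

- at the start none of the gas is in solution

* the best flask by amount of target, in percent of the electrophile charged; "all alike" if 1.5 percentage points covers them all (north-east / south-east / north-west / south-west / all alike)
* amount of target at the end, in percent of the electrophile charged, north-east
* amount of target at the end, in percent of the electrophile charged, south-east
* amount of target at the end, in percent of the electrophile charged, north-west
* amount of target at the end, in percent of the electrophile charged, south-west

**Bench note.** Eta gains 28.7% in its first 20.0 min but 14 percentage points in the next. Steady making against first-order loss shrinks such gains by a constant factor, so its logarithm gives, as a reading from eta with eta's scatter, the fade decade, the time in which unfed target falls by a factor of 10: 61.1 min.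

**At the end.** South-east has eta's charge. At eta's opening rate this reckoning gives its electrophile 52.6 min, which leaves 0.612 decades of fade, so the estimate takes target from eta's last 45.3% to 11.1%. Free base never varied in the runs, so north-east is taken as equal to south-east. The electrophile additions end at 80 min, leaving 0.164 decades, fewer than south-east, so the west flasks should lead. Those additions are not to be hurried, and no flask is to stand past 1.5 h.

**The forecast.** It differs from this reckoning: south-east leads at 52%, with north-east 42%, north-west 51% and south-west 51%. Its ground is that “slow capture of gas by base sets it”.

**The result.** The best flask is north-west at 33.2%, then south-west at 28.2%. North-east gives 16.3% and south-east 16.3%.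

    gas ⇌ nucleophile, rate k1*(csat - [nucleophile]) (kL = 0.00920 /s)
    target ⇌ isomer of the product (K = 16.0, k = 5.79 × 10⁻⁴ /s)
    electrophile + nucleophile → acid set free + target (k = 3.14 /M/s)
    acid set free + free base ⇌ salt of the base (K = 12600 /M, k = 0.0322 /M/s)
    nucleophile + acid set free ⇌ protonated nucleophile, settled at all times (K = 1.13 × 10⁶ /M)

**Fade floor.** After 15.0 h, south-east holds 5.88% target and 94.1% isomer of the product. South-east read at 2.5 h has 0.982 decades more than at 1.5 h, so its excess of 10 points over that long-standing amount leaves 6.97% target. That neighbour reads 7.01%.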